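**Plan**
- Retrosynthesis first cuts the depside ester C(=O)–O bond between the C1' carboxyl of ring A and the C4 oxygen of ring B, and the C5'–Cl bond.
- Ring A (C1' carboxyl, C2' OMe, C3' Me, C4' OH, C5' Cl, C6' Me) is then cut across C5'–C6', C2'–C3', C4'–C5' and C1'–C2' to an α'-diazo enone ester and 1-(triisopropylsiloxy)propyne.
- Enabling feature: ring A is a resorcinol carboxylate whose meta oxygens at C2' and C4' flank C3'–Me. A ketene carbonyl (giving free C2'–OH) and an O-silyl ynol ether (giving C3'–Me and C4'–OSi) deliver this pattern with the two oxygens already differentiated.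
- Forward: the ynol ether (step 1) and the diazo enone (steps 2–3) are merged into ring A (step 4), followed by 2'-O-methylation and debenzylation (steps 5–6). The ring B phenol is made from methyl atratate by C5 methylation and 2-O-methylation (steps 7–11). Esterification, desilylation and C5' chlorination finish the route (steps 12–14).
- Stereochemistry: the target has no stereocentre. The only stereochemical element on the way is the E alkene of the diazo enone, set in the Wittig step and consumed in the ring closure.

Key step: step 4

Remark: ring A is numbered C1' (carboxyl-bearing carbon) to C6' as above and ring B C1 (CO2Me) to C6. The diazo enone is reached by diazo transfer to a methyl ketone, not by acylation of diazomethane, because diazomethane would add as a 1,3-dipole to the fumarate-like double bond.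

**Route**

Step 1
Reactants: 1 ethyl acetate
Product: 4 1-(triisopropylsiloxy)prop-1-yne, via lithium hemiketal alkoxide adduct 2 (not isolated), via lithium propynolate 3 (not isolated)
Conditions: CH2Br2, lithium 2,2,6,6-tetramethylpiperidide (from the amine and n-BuLi), THF, −78 °C; then n-BuLi, −78 °C → rt; then iPr3SiCl, −78 °C → rt
Reagents that add atoms: dibromomethane BrCBr; chlorotriisopropylsilane CC(C)[Si](Cl)(C(C)C)C(C)C
Why: Kowalski ynolate homologation, in which dibromomethyllithium adds to the ester, bromine–lithium exchange triggers a carbenoid 1,2-shift to the lithium ynolate, and the bulky chlorosilane should silylate on oxygen to give the ynol ether.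

Step 2
Reactants: 5 butane-2,3-dione (excess); 6 benzyl (triphenylphosphoranylidene)acetate
Product: 7 benzyl (2E)-3-methyl-4-oxopent-2-enoate
Conditions: CH2Cl2, rt
Reagents that add atoms: none
Why: Wittig olefination of one carbonyl of the symmetrical 1,2-dione by a stabilised ylide should give the E alkene (ester trans to acetyl), the excess of volatile dione suppressing double olefination.

Step 3
Reactants: 7 benzyl (2E)-3-methyl-4-oxopent-2-enoate
Product: 9 benzyl (2E)-5-diazo-3-methyl-4-oxopent-2-enoate, via trifluoroacetyl ketone 8 (not isolated)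
Conditions: LiN(SiMe3)2, THF, −78 °C (7 added to the base); CF3CO2CH2CF3, −78 °C; aqueous HCl work-up, crude 8 carried on; then 4-acetamidobenzenesulfonyl azide, Et3N, H2O (1 equiv), MeCN, rt
Reagents that add atoms: 4-acetamidobenzenesulfonyl azide CC(=O)Nc1ccc(cc1)S(=O)(=O)N=[N+]=[N-]
Why: Detrifluoroacetylative diazo transfer, in which kinetic deprotonation of the methyl ketone and Claisen trifluoroacetylation activate the α' carbon as a 1,3-diketone that accepts N2 from the sulfonyl azide with loss of the trifluoroacetyl group, the standard entry to α'-diazo enones.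

Step 4
Reactants: 9 benzyl (2E)-5-diazo-3-methyl-4-oxopent-2-enoate; 4 1-(triisopropylsiloxy)prop-1-yne
Product: 14 benzyl 2-hydroxy-3,6-dimethyl-4-(triisopropylsiloxy)benzoate, via vinylketene 10 (not isolated), via vinylcyclobutenone 11 (not isolated), via dienylketene 12 (not isolated), via cyclohexadienone 13 (not isolated)
Conditions: hν (254 nm, low-pressure Hg lamp, Vycor), degassed ClCH2CH2Cl, rt; then 80 °C
Reagents that add atoms: none
Why: Irradiation expels N2 and the alkenyl group migrates (photochemical Wolff rearrangement, C5'–C6') to vinylketene 10, whose carbonyl carbon is attacked by the methyl-bearing carbon of ynol ether 4 in a [2+2] cycloaddition (C2'–C3' and C4'–C5') that gives 4-alkenylcyclobutenone 11. On heating, 11 should open by four-electron conrotatory electrocyclic cleavage to dienylketene 12, ring A then closes by thermal six-electron disrotatory electrocyclisation between the ketene carbon and the ester-bearing alkene carbon (C1'–C2'), and the β-keto ester 13 tautomerises to the salicylate. The closest known reaction type is the photochemical variant of the Danheiser benzannulation of α-diazo enones with siloxyalkynes, which gives resorcinol monosilyl ethers. No stereocentre survives, since those of 11 and 13 are transient and the E alkene from step 2, which keeps the ester on the outside of the cyclisation terminus, is consumed. The step needs the regiochemistry of the [2+2] addition, and this is secured by the polarity of the O-silyl ynol ether (nucleophilic at the carbon β to oxygen) against the electrophilic ketene carbon, which places C3'–Me between the free C2'–OH (former ketene oxygen) and C4'–OSi. Chemoselectivity for the ketene over the enoate should follow from the far higher electrophilicity of the ketene towards the electron-rich alkyne.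

Step 5
Reactants: 14 benzyl 2-hydroxy-3,6-dimethyl-4-(triisopropylsiloxy)benzoate
Product: 15 benzyl 2-methoxy-3,6-dimethyl-4-(triisopropylsiloxy)benzoate
Conditions: MeI, K2CO3, acetone, reflux
Reagents that add atoms: iodomethane CI
Why: Williamson O-methylation of the chelated salicylate phenol, under which the hindered aryl triisopropylsilyl ether and the benzyl ester should survive.

Step 6
Reactants: 15 benzyl 2-methoxy-3,6-dimethyl-4-(triisopropylsiloxy)benzoate
Product: 16 2-methoxy-3,6-dimethyl-4-(triisopropylsiloxy)benzoic acid
Conditions: H2 (1 atm), Pd/C, EtOAc, rt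
Reagents that add atoms: none
Why: Catalytic hydrogenolysis of the benzyl ester should free the acid without touching the silyl ether or the aryl methyl ether.

Step 7
Reactants: 17 methyl 2,4-dihydroxy-3,6-dimethylbenzoate (methyl atratate)
Product: 18 methyl 5-formyl-2,4-dihydroxy-3,6-dimethylbenzoate
Conditions: Cl2CHOMe, TiCl4, CH2Cl2, 0 °C → rt; then aqueous HCl
Reagents that add atoms: dichloromethyl methyl ether COC(Cl)Cl; water O
Why: Rieche formylation, an electrophilic aromatic substitution that can occur only at C5, the one free ring position, which is ortho to 4-OH and para to 2-OH.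

Step 8
Reactants: 18 methyl 5-formyl-2,4-dihydroxy-3,6-dimethylbenzoate
Product: 19 methyl 2,4-dihydroxy-3,5,6-trimethylbenzoate
Conditions: H2 (4 atm), Pd/C, AcOH, 50 °C
Reagents that add atoms: none
Why: Hydrogenolysis of a hydroxy-activated benzaldehyde to the methyl arene via the benzylic alcohol, the classical conversion of formyl resorcinol esters into their C-methyl homologues.

Step 9
Reactants: 19 methyl 2,4-dihydroxy-3,5,6-trimethylbenzoate
Product: 20 methyl 4-(benzyloxy)-2-hydroxy-3,5,6-trimethylbenzoate
Conditions: BnBr (1.05 equiv), K2CO3, acetone, reflux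
Reagents that add atoms: benzyl bromide BrCc1ccccc1
Why: Williamson etherification that should select 4-OH, because 2-OH is hydrogen-bonded to the ester carbonyl and reacts far more slowly under mild carbonate conditions.

Step 10
Reactants: 20 methyl 4-(benzyloxy)-2-hydroxy-3,5,6-trimethylbenzoate
Product: 21 methyl 4-(benzyloxy)-2-methoxy-3,5,6-trimethylbenzoate
Conditions: MeI, K2CO3, DMF, 50 °C
Reagents that add atoms: iodomethane CI
Why: Williamson methylation of the remaining chelated phenol under more forcing conditions, with no other nucleophilic site left.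

Step 11
Reactants: 21 methyl 4-(benzyloxy)-2-methoxy-3,5,6-trimethylbenzoate
Product: 22 methyl 4-hydroxy-2-methoxy-3,5,6-trimethylbenzoate
Conditions: H2 (1 atm), Pd/C, EtOAc, rt
Reagents that add atoms: none
Why: Hydrogenolysis of the aryl benzyl ether should release the ring B phenol and leave the methyl ester and the methyl ether intact.

Step 12
Reactants: 16 2-methoxy-3,6-dimethyl-4-(triisopropylsiloxy)benzoic acid; 22 methyl 4-hydroxy-2-methoxy-3,5,6-trimethylbenzoate
Product: 24 methyl 2-methoxy-4-{[2-methoxy-3,6-dimethyl-4-(triisopropylsiloxy)benzoyl]oxy}-3,5,6-trimethylbenzoate, via mixed trifluoroacetic anhydride 23 (not isolated)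
Conditions: (CF3CO)2O, toluene, 0 °C → rt
Reagents that add atoms: none
Why: Mixed-anhydride esterification, in which the electron-rich 2,6-disubstituted acid is activated to an acylium-like electrophile that O-acylates the hindered phenol, the usual way to depside esters, ring B offering no free position for C-acylation.

Step 13
Reactants: 24 methyl 2-methoxy-4-{[2-methoxy-3,6-dimethyl-4-(triisopropylsiloxy)benzoyl]oxy}-3,5,6-trimethylbenzoate
Product: 25 methyl 4-[(4-hydroxy-2-methoxy-3,6-dimethylbenzoyl)oxy]-2-methoxy-3,5,6-trimethylbenzoate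
Conditions: Bu4NF, AcOH, THF, 0 °C
Reagents that add atoms: none
Why: Fluoride-induced cleavage of the aryl silyl ether, buffered with acetic acid so that the liberated phenoxide cannot attack the depside ester.

Step 14
Reactants: 25 methyl 4-[(4-hydroxy-2-methoxy-3,6-dimethylbenzoyl)oxy]-2-methoxy-3,5,6-trimethylbenzoate
Product: 26 methyl 4-[(5-chloro-4-hydroxy-2-methoxy-3,6-dimethylbenzoyl)oxy]-2-methoxy-3,5,6-trimethylbenzoate
Conditions: SO2Cl2 (1.05 equiv), CH2Cl2, 0 °C
Reagents that add atoms: sulfuryl chloride O=S(=O)(Cl)Cl
Why: Electrophilic aromatic chlorination of the phenol at C5', the only unsubstituted aromatic position in the molecule, which is ortho to C4'–OH and para to C2'–OMe.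

**Compound list**

1 | ethyl acetate | CCOC(C)=O | starting material
2 | lithium 1,1-dibromo-2-ethoxypropan-2-olate (racemic, transient) | CCOC(C)([O-])C(Br)Br.[Li+] | intermediate
3 | lithium prop-1-yn-1-olate | CC#C[O-].[Li+] | intermediate
4 | 1-(triisopropylsiloxy)prop-1-yne | CC#CO[Si](C(C)C)(C(C)C)C(C)C | intermediate
5 | butane-2,3-dione | CC(=O)C(C)=O | starting material
6 | benzyl (triphenylphosphoranylidene)acetate | O=C(C=P(c1ccccc1)(c1ccccc1)c1ccccc1)OCc1ccccc1 | starting material
7 | benzyl (2E)-3-methyl-4-oxopent-2-enoate | CC(=O)/C(C)=C/C(=O)OCc1ccccc1 | intermediate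
8 | benzyl (2E)-7,7,7-trifluoro-3-methyl-4,6-dioxohept-2-enoate | O=C(CC(=O)/C(C)=C/C(=O)OCc1ccccc1)C(F)(F)F | intermediate
9 | benzyl (2E)-5-diazo-3-methyl-4-oxopent-2-enoate | [N-]=[N+]=CC(=O)/C(C)=C/C(=O)OCc1ccccc1 | intermediate
10 | benzyl (2E)-3-methyl-5-oxopenta-2,4-dienoate (vinylketene) | O=C=C/C(C)=C/C(=O)OCc1ccccc1 | intermediate
11 | benzyl (2E)-3-[3-methyl-4-oxo-2-(triisopropylsiloxy)cyclobut-2-en-1-yl]but-2-enoate (racemic, transient) | CC1=C(O[Si](C(C)C)(C(C)C)C(C)C)C(/C(C)=C/C(=O)OCc2ccccc2)C1=O | intermediate
12 | benzyl (2E,4E)-3,6-dimethyl-7-oxo-5-(triisopropylsiloxy)hepta-2,4,6-trienoate (dienylketene) | O=C=C(C)/C(O[Si](C(C)C)(C(C)C)C(C)C)=C\C(C)=C\C(=O)OCc1ccccc1 | intermediate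
13 | benzyl 3,6-dimethyl-2-oxo-4-(triisopropylsiloxy)cyclohexa-3,5-diene-1-carboxylate (racemic, transient) | CC1=CC(O[Si](C(C)C)(C(C)C)C(C)C)=C(C)C(=O)C1C(=O)OCc1ccccc1 | intermediate
14 | benzyl 2-hydroxy-3,6-dimethyl-4-(triisopropylsiloxy)benzoate | Cc1cc(O[Si](C(C)C)(C(C)C)C(C)C)c(C)c(O)c1C(=O)OCc1ccccc1 | intermediate
15 | benzyl 2-methoxy-3,6-dimethyl-4-(triisopropylsiloxy)benzoate | COc1c(C)c(O[Si](C(C)C)(C(C)C)C(C)C)cc(C)c1C(=O)OCc1ccccc1 | intermediate
16 | 2-methoxy-3,6-dimethyl-4-(triisopropylsiloxy)benzoic acid | COc1c(C)c(O[Si](C(C)C)(C(C)C)C(C)C)cc(C)c1C(=O)O | intermediate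
17 | methyl 2,4-dihydroxy-3,6-dimethylbenzoate (methyl atratate) | COC(=O)c1c(C)cc(O)c(C)c1O | starting material
18 | methyl 5-formyl-2,4-dihydroxy-3,6-dimethylbenzoate | COC(=O)c1c(C)c(C=O)c(O)c(C)c1O | intermediate
19 | methyl 2,4-dihydroxy-3,5,6-trimethylbenzoate | COC(=O)c1c(C)c(C)c(O)c(C)c1O | intermediate
20 | methyl 4-(benzyloxy)-2-hydroxy-3,5,6-trimethylbenzoate | COC(=O)c1c(C)c(C)c(OCc2ccccc2)c(C)c1O | intermediate
21 | methyl 4-(benzyloxy)-2-methoxy-3,5,6-trimethylbenzoate | COC(=O)c1c(C)c(C)c(OCc2ccccc2)c(C)c1OC | intermediate
22 | methyl 4-hydroxy-2-methoxy-3,5,6-trimethylbenzoate | COC(=O)c1c(C)c(C)c(O)c(C)c1OC | intermediate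
23 | 2-methoxy-3,6-dimethyl-4-(triisopropylsiloxy)benzoic trifluoroacetic anhydride | COc1c(C)c(O[Si](C(C)C)(C(C)C)C(C)C)cc(C)c1C(=O)OC(=O)C(F)(F)F | intermediate
24 | methyl 2-methoxy-4-{[2-methoxy-3,6-dimethyl-4-(triisopropylsiloxy)benzoyl]oxy}-3,5,6-trimethylbenzoate | COC(=O)c1c(C)c(C)c(OC(=O)c2c(C)cc(O[Si](C(C)C)(C(C)C)C(C)C)c(C)c2OC)c(C)c1OC | intermediate
25 | methyl 4-[(4-hydroxy-2-methoxy-3,6-dimethylbenzoyl)oxy]-2-methoxy-3,5,6-trimethylbenzoate | COC(=O)c1c(C)c(C)c(OC(=O)c2c(C)cc(O)c(C)c2OC)c(C)c1OC | intermediate
26 | methyl 4-[(5-chloro-4-hydroxy-2-methoxy-3,6-dimethylbenzoyl)oxy]-2-methoxy-3,5,6-trimethylbenzoate | COC(=O)c1c(C)c(C)c(OC(=O)c2c(C)c(Cl)c(O)c(C)c2OC)c(C)c1OC | target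

**Totals**

Total step count: 14. Longest linear sequence: 8 steps (steps 2, 3, 4, 5, 6, 12, 13, 14; the ring B branch, steps 7–11 followed by 12–14, is equally long).

**Steps most likely to fail**

Step 4. The photolysis could be diverted before the alkyne traps the ketene: E/Z photoisomerisation of the enoate, dipolar self-addition of the diazo group to the electron-poor alkene, or dimerisation of the electron-poor vinylketene; the thermal stage could also stall at the cyclobutenone. Fallback, setting out from 17 and returning at 14: saponification of 17 (aqueous NaOH, 50 °C, cold acidification to limit decarboxylation) would give 2,4-dihydroxy-3,6-dimethylbenzoic acid F1. Carboxylate alkylation (BnBr, KHCO3, DMF, rt) would give benzyl 2,4-dihydroxy-3,6-dimethylbenzoate F2, and silylation of the non-chelated 4-OH (iPr3SiCl, imidazole, DMF) would give 14. This gives up the de novo construction of ring A and is held only as a safety net.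

Step 3. The lithium enolate of 7 sits next to a strongly electrophilic 4-oxo-enoate, so γ-deprotonation at the C3 methyl or conjugate self-addition could lead to oligomers before trifluoroacetylation. Fallback, setting out from 7 and returning at 9: acid-mediated bromination of the acetyl methyl group (PhNMe3Br3, THF, 0 °C) would give benzyl (2E)-5-bromo-3-methyl-4-oxopent-2-enoate F3. Treatment with N,N'-ditosylhydrazine and DBU (THF, 0 °C) would then deliver 9 by N-alkylation and double sulfinate elimination, with no enolate of the enone involved.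

Step 12. Acyl transfer between two di-ortho-substituted partners may be slow, which would let C-acylation of ring A at C5' or acid-induced loss of the silyl group compete. Fallback, setting out from 16 and returning at 24: oxalyl chloride with catalytic DMF (CH2Cl2, 0 °C → rt) would give 2-methoxy-3,6-dimethyl-4-(triisopropylsiloxy)benzoyl chloride F4. This is then added to the sodium phenoxide of 22 (NaH, THF, 0 °C → rt), an irreversible anionic acylation under non-acidic conditions.

**Further compounds**

F1 | step 4 | 2,4-dihydroxy-3,6-dimethylbenzoic acid | Cc1cc(O)c(C)c(O)c1C(=O)O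
F2 | step 4 | benzyl 2,4-dihydroxy-3,6-dimethylbenzoate | Cc1cc(O)c(C)c(O)c1C(=O)OCc1ccccc1
F3 | step 3 | benzyl (2E)-5-bromo-3-methyl-4-oxopent-2-enoate | BrCC(=O)/C(C)=C/C(=O)OCc1ccccc1
F4 | step 12 | 2-methoxy-3,6-dimethyl-4-(triisopropylsiloxy)benzoyl chloride | COc1c(C)c(O[Si](C(C)C)(C(C)C)C(C)C)cc(C)c1C(=O)Cl
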